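**Assumption:** atom labels C1–C15 follow germacrane numbering of the target (C6–O lactone, C12 lactone carbonyl, C13 exo-methylene, C14 formyl carbon, C15 hydroxymethyl carbon). The target is (6R,7S,8S,9S), with C2 cis to C9 across C1=C10 and C3 cis to C6 across C4=C5.

## Retrosynthetic overview

1. Target 29 ← end-game on macrolactone acetonide 22: acetonide off, two angelates on, C14 oxidised to the aldehyde, C15 unmasked.
2. 22 ← bromo-enal 20 by one electroreductive, chromium-catalysed intramolecular 2-(methoxycarbonyl)allylation. The C6–C7 bond closes the ten-membered carbocycle first, and the alkoxide then closes the five-membered lactone in the same operation.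
3. 20 ← aldehyde 16 by Morita–Baylis–Hillman reaction at C7, C6 alcohol oxidation and allylic bromination.
4. 16 ← Wittig union (C1=C10) of ketone 5 (L-arabinose: C7, C8, C9, C10, C14) with phosphonium salt 13 (but-2-yne-1,4-diol plus allyl chloride: C1–C6, C15).
5. C8 and C9 come from L-arabinose C2 and C3; C6 and C7 are set in the ring closure under control of C8/C9.

## Route

Step 1
Reactants: 1 L-arabinose
Product: 2 L-arabinose diethyl dithioacetal
Conditions: EtSH, conc. HCl, 0 °C
Reagents that add atoms: ethanethiol, CCS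
Why: Acid-catalysed dithioacetalisation traps the open-chain aldose, masking C1 (future C7) as an aldehyde equivalent without touching the stereocentres.

Step 2
Reactants: 2 L-arabinose diethyl dithioacetal
Product: 3 5-O-TBDPS-L-arabinose diethyl dithioacetal
Conditions: TBDPSCl (1.05 equiv), imidazole, DMF, 0 °C
Reagents that add atoms: tert-butyl(chloro)diphenylsilane, CC(C)(C)[Si](Cl)(c1ccccc1)c1ccccc1
Why: Selective silyl ether formation at the only primary hydroxyl (future C14–O) by steric control of the bulky silyl chloride.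

Step 3
Reactants: 3 5-O-TBDPS-L-arabinose diethyl dithioacetal
Product: 4 2,3-O-isopropylidene-5-O-TBDPS-L-arabinose diethyl dithioacetal
Conditions: 2,2-dimethoxypropane, p-TsOH·H2O (cat.), acetone, rt (equilibrating)
Reagents that add atoms: 2,2-dimethoxypropane, COC(C)(C)OC
Why: Thermodynamic acetonide formation, in which the trans-dioxolane across the threo 2,3-diol is favoured over the cis-dioxolane across the erythro 3,4-diol, leaves 4-OH free (the minor 3,4-isomer can be re-equilibrated).

Step 4
Reactants: 4 2,3-O-isopropylidene-5-O-TBDPS-L-arabinose diethyl dithioacetal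
Product: 5 2,3-O-isopropylidene-5-O-TBDPS-L-threo-pentos-4-ulose diethyl dithioacetal
Conditions: (COCl)2, DMSO, CH2Cl2, −78 °C; then Et3N, −78 → 0 °C
Reagents that add atoms: none
Why: Swern oxidation of the remaining secondary alcohol tolerates the dithioacetal, and the trans-dioxolane disfavours epimerisation α to the new C10 ketone.

Step 5
Reactants: 6 but-2-yne-1,4-diol
Product: 7 4-[(4-methoxybenzyl)oxy]but-2-yn-1-ol
Conditions: NaH (1 equiv), 4-methoxybenzyl chloride (1 equiv), Bu4NI (cat.), THF/DMF, 0 °C → rt; diol in threefold excess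
Reagents that add atoms: 4-methoxybenzyl chloride, COc1ccc(CCl)cc1
Why: Williamson etherification with excess symmetric diol gives the mono-ether statistically.

Step 6
Reactants: 7 4-[(4-methoxybenzyl)oxy]but-2-yn-1-ol
Product: 9 (Z)-3-iodo-4-[(4-methoxybenzyl)oxy]but-2-en-1-ol, via cyclic sodium alkenylalanate 8 (not isolated)
Conditions: NaAlH2(OCH2CH2OMe)2, THF, 0 °C → rt; then I2, THF, −78 → 0 °C
Reagents that add atoms: iodine, II
Why: Hydroxyl-directed trans-hydroalumination puts aluminium on the distal alkyne carbon, and iodinolysis with retention gives the Z-iodide, fixing C15 trans to C6.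

Step 7
Reactants: 9 (Z)-3-iodo-4-[(4-methoxybenzyl)oxy]but-2-en-1-ol; 10 allyl chloride
Product: 12 (E)-6-chloro-3-{[(4-methoxybenzyl)oxy]methyl}hex-2-en-1-ol, via B-(3-chloropropyl)-9-BBN 11 (not isolated)
Conditions: 10, 9-BBN, THF, 0 °C → rt; then 9, Pd(dppf)Cl2 (5 mol%), AsPh3 (10 mol%), aq. K3PO4, DMF, rt
Reagents that add atoms: none
Why: Anti-Markovnikov hydroboration followed by B-alkyl Suzuki–Miyaura coupling proceeds with retention at the alkenyl iodide, so the C3 chain ends cis to C6.

Step 8
Reactants: 12 (E)-6-chloro-3-{[(4-methoxybenzyl)oxy]methyl}hex-2-en-1-ol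
Product: 13 [(E)-6-hydroxy-4-{[(4-methoxybenzyl)oxy]methyl}hex-4-en-1-yl]triphenylphosphonium iodide
Conditions: NaI (1.5 equiv), PPh3 (1.2 equiv), MeCN, reflux
Reagents that add atoms: triphenylphosphine, c1ccc(P(c2ccccc2)c2ccccc2)cc1; sodium iodide, [Na+].[I-]
Why: Finkelstein exchange and SN2 quaternisation of the phosphine occur in one pot at the primary halide.

Step 9
Reactants: 13 [(E)-6-hydroxy-4-{[(4-methoxybenzyl)oxy]methyl}hex-4-en-1-yl]triphenylphosphonium iodide; 5 2,3-O-isopropylidene-5-O-TBDPS-L-threo-pentos-4-ulose diethyl dithioacetal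
Product: 15 seco-diene dithioacetal (8,9-O-isopropylidene; 14-OTBDPS; 15-OPMB; 6-OH; C2 cis to C9; C3 cis to C6), via sodium alkoxide ylide 14 (not isolated)
Conditions: 13, NaN(SiMe3)2 (2.1 equiv per 13), THF, −78 → 0 °C; then 5, −78 °C → rt; aqueous work-up
Reagents that add atoms: none
Why: Wittig olefination of an α,α′-dioxygenated ketone with a salt-free non-stabilised ylide is expected to put the ylide chain cis to the bulkier dioxolanyl arm (as with α-alkoxy ketones and protected ketoses), giving the C2/C9-cis olefin, while the trans-dioxolane keeps C8 and C9 intact.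

Step 10
Reactants: 15 seco-diene dithioacetal
Product: 16 seco-diene C7 aldehyde
Conditions: I2, NaHCO3, acetone/H2O, 0 °C
Reagents that add atoms: water, O
Why: Iodine-mediated oxidative hydrolysis of the dithioacetal under bicarbonate buffer releases the aldehyde; the trans-dioxolane prevents epimerisation at C8.

Step 11
Reactants: 16 seco-diene C7 aldehyde; 17 methyl acrylate
Product: 18 Morita–Baylis–Hillman adduct (C7 carbinol; both epimers)
Conditions: methyl acrylate (excess), DABCO (1 equiv), MeOH (cat.), rt, 3–5 d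
Reagents that add atoms: none
Why: Morita–Baylis–Hillman reaction of the activated α-alkoxy aldehyde forms C7–C11; the C7 carbinol configuration is irrelevant because C7 becomes sp2 in step 13.

Step 12
Reactants: 18 Morita–Baylis–Hillman adduct
Product: 19 Morita–Baylis–Hillman adduct C6 enal
Conditions: TEMPO (10 mol%), PhI(OAc)2 (1.1 equiv), CH2Cl2, rt
Reagents that add atoms: none
Why: Oxoammonium-mediated (TEMPO) oxidation is selective for the primary allylic alcohol over the secondary carbinol and does not isomerise the C4=C5 geometry.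

Step 13
Reactants: 19 Morita–Baylis–Hillman adduct C6 enal
Product: 20 (Z)-2-(bromomethyl)enoate enal
Conditions: NBS, Me2S, CH2Cl2, −20 → 0 °C
Reagents that add atoms: N-bromosuccinimide, O=C1CCC(=O)N1Br
Why: Corey–Kim-type activation of the carbinol followed by SN2′ bromide delivery (allylic transposition) gives the thermodynamically preferred Z-2-(bromomethyl)enoate under neutral conditions.

Step 14
Reactants: 20 (Z)-2-(bromomethyl)enoate enal
Product: 22 macrolactone acetonide, via hydroxy ester 21 (not isolated)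
Conditions: undivided cell, Al anode (sacrificial), Ni-foam cathode, CrCl3(thf)3 (20 mol%), Bu4NBr (0.1 M), DMF, constant current 3 mA, 20 added over 10 h (final 2 mM), rt; then aq. citric acid; PPTS (cat.), CH2Cl2, rt
Reagents that add atoms: none
Why: Proposed new method: cathodic reduction of the trivalent chromium precatalyst gives divalent chromium, which inserts into the allylic C–Br bond of 20; the resulting 2-(methoxycarbonyl)allylchromium adds through its γ-carbon C7 to the tethered enal in a chair-like six-membered transition state (anti addition, H6/H7 trans), on the C7 face anti to the C8–C9 bond with H8 eclipsing the olefin (allylic 1,3-strain), which should fix 6R,7S under control of the arabinose-derived C8; trivalent aluminium ions from the anode free chromium from the alkoxide for re-reduction and hydroxy ester 21 lactonises; the closest known chemistry is the stoichiometric CrCl2 Nozaki–Hiyama–Kishi macrocyclisation of 2-(bromomethyl)enoate aldehydes to germacranolides and the intermolecular chromium-catalysed electroreductive allylation of aldehydes, neither shown as an electrocatalytic ten-membered-ring closure with lactonisation.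

Step 15
Reactants: 22 macrolactone acetonide
Product: 23 macrolactone 8,9-diol
Conditions: AcOH/H2O (4:1), 45 °C
Reagents that add atoms: none
Why: Acid-catalysed acetal hydrolysis removes the isopropylidene group while the TBDPS ether, PMB ether and lactone survive.

Step 16
Reactants: 23 macrolactone 8,9-diol; 24 angelic acid
Product: 26 8,9-di-O-angeloyl macrolactone, via angelic 2,4,6-trichlorobenzoic anhydride 25 (not isolated)
Conditions: 24 (6 equiv), 2,4,6-Cl3C6H2COCl (6 equiv), Et3N, toluene, rt, filter; then 23, toluene, 80 °C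
Reagents that add atoms: none
Why: Yamaguchi-type mixed-anhydride acylation without a nucleophilic catalyst esterifies both hindered secondary alcohols and avoids angelate-to-tiglate isomerisation; no stereocentre is involved.

Step 17
Reactants: 26 8,9-di-O-angeloyl macrolactone
Product: 27 14-hydroxy 15-O-PMB bis-angelate
Conditions: HF·pyridine, pyridine, THF, 0 °C → rt
Reagents that add atoms: none
Why: Fluoride-mediated Si–O cleavage removes the TBDPS group; the esters, lactone and PMB ether are inert.

Step 18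
Reactants: 27 14-hydroxy 15-O-PMB bis-angelate
Product: 28 14-oxo 15-O-PMB bis-angelate
Conditions: Dess–Martin periodinane, NaHCO3, CH2Cl2, 0 °C → rt
Reagents that add atoms: none
Why: Dess–Martin oxidation of the only free (allylic) alcohol gives the enal, whose C2/C9-cis geometry is also the thermodynamically preferred one; oxidising after acylation avoids lactol formation with a free 8-OH.

Step 19
Reactants: 28 14-oxo 15-O-PMB bis-angelate
Product: 29 CNP0139154.1 (target)
Conditions: DDQ (1.5 equiv), CH2Cl2/pH 7 phosphate buffer (10:1), 0 °C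
Reagents that add atoms: none
Why: Oxidative PMB ether cleavage by DDQ (benzylic hydride abstraction, hemiacetal collapse) frees the C15 alcohol without touching the angelates, enal or α-methylene lactone.

## Compound list

1 | L-arabinose (written in the open-chain aldehydo form) | O=C[C@H](O)[C@@H](O)[C@@H](O)CO | starting material
2 | L-arabinose diethyl dithioacetal | CCSC(SCC)[C@H](O)[C@@H](O)[C@@H](O)CO | intermediate
3 | 5-O-(tert-butyldiphenylsilyl)-L-arabinose diethyl dithioacetal | CCSC(SCC)[C@H](O)[C@@H](O)[C@@H](O)CO[Si](c1ccccc1)(c1ccccc1)C(C)(C)C | intermediate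
4 | 2,3-O-isopropylidene-5-O-TBDPS-L-arabinose diethyl dithioacetal (trans-dioxolane, free 4-OH) | CCSC(SCC)[C@@H]1OC(C)(C)O[C@H]1[C@@H](O)CO[Si](c2ccccc2)(c2ccccc2)C(C)(C)C | intermediate
5 | 2,3-O-isopropylidene-5-O-TBDPS-L-threo-pentos-4-ulose diethyl dithioacetal (C10 ketone; C7 dithioacetal; C14–OTBDPS) | CCSC(SCC)[C@@H]1OC(C)(C)O[C@H]1C(=O)CO[Si](c2ccccc2)(c2ccccc2)C(C)(C)C | intermediate
6 | but-2-yne-1,4-diol | OCC#CCO | starting material
7 | 4-[(4-methoxybenzyl)oxy]but-2-yn-1-ol | OCC#CCOCc1ccc(OC)cc1 | intermediate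
8 | cyclic sodium alkenylalanate (five-membered O–Al–C ring, Al on the carbon bearing CH2OPMB) | [Na+].COCCO[Al-]1(OCCOC)OCC=C1COCc2ccc(OC)cc2 | intermediate
9 | (Z)-3-iodo-4-[(4-methoxybenzyl)oxy]but-2-en-1-ol | OC/C=C(\I)COCc1ccc(OC)cc1 | intermediate
10 | allyl chloride | C=CCCl | starting material
11 | B-(3-chloropropyl)-9-borabicyclo[3.3.1]nonane | ClCCCB1C2CCCC1CCC2 | intermediate
12 | (E)-6-chloro-3-{[(4-methoxybenzyl)oxy]methyl}hex-2-en-1-ol (chloropropyl chain cis to CH2OH) | OC/C=C(\CCCCl)COCc1ccc(OC)cc1 | intermediate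
13 | [(E)-6-hydroxy-4-{[(4-methoxybenzyl)oxy]methyl}hex-4-en-1-yl]triphenylphosphonium iodide | OC/C=C(\CCC[P+](c1ccccc1)(c1ccccc1)c1ccccc1)COCc1ccc(OC)cc1.[I-] | intermediate
14 | sodium alkoxide ylide derived from 13 | [Na+].[O-]C/C=C(\CCC=P(c1ccccc1)(c1ccccc1)c1ccccc1)COCc1ccc(OC)cc1 | intermediate
15 | seco-diene dithioacetal: C7 CH(SEt)2, 8,9-O-isopropylidene (8S,9S series from arabinose), C10 bearing CH2OTBDPS, C1=C10 with C2 cis to C9, C4 bearing CH2OPMB, C4=C5 with C3 cis to C6, C6 CH2OH | CCSC(SCC)[C@@H]1OC(C)(C)O[C@H]1/C(CO[Si](c2ccccc2)(c2ccccc2)C(C)(C)C)=C\CC/C(COCc2ccc(OC)cc2)=C\CO | intermediate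
16 | seco-diene C7 aldehyde (as 15 with C7 = CHO) | O=C[C@@H]1OC(C)(C)O[C@H]1/C(CO[Si](c2ccccc2)(c2ccccc2)C(C)(C)C)=C\CC/C(COCc2ccc(OC)cc2)=C\CO | intermediate
17 | methyl acrylate | C=CC(=O)OC | starting material
18 | Morita–Baylis–Hillman adduct: methyl 2-methylene-3-hydroxy ester at C7 (both C7 epimers), otherwise as 16 | C=C(C(=O)OC)C(O)[C@@H]1OC(C)(C)O[C@H]1/C(CO[Si](c2ccccc2)(c2ccccc2)C(C)(C)C)=C\CC/C(COCc2ccc(OC)cc2)=C\CO | intermediate
19 | Morita–Baylis–Hillman adduct C6 enal (as 18 with C6 = CHO; both C7 epimers) | C=C(C(=O)OC)C(O)[C@@H]1OC(C)(C)O[C@H]1/C(CO[Si](c2ccccc2)(c2ccccc2)C(C)(C)C)=C\CC/C(COCc2ccc(OC)cc2)=C\C=O | intermediate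
20 | (Z)-2-(bromomethyl)enoate enal: C7=C11 with C8 cis to CH2Br, methyl ester at C12, C6 aldehyde, 8,9-acetonide, 14-OTBDPS, 15-OPMB | COC(=O)/C(CBr)=C/[C@@H]1OC(C)(C)O[C@H]1/C(CO[Si](c2ccccc2)(c2ccccc2)C(C)(C)C)=C\CC/C(COCc2ccc(OC)cc2)=C\C=O | intermediate
21 | ten-membered hydroxy ester (6R,7S): C6–OH, C7 bearing the methyl acrylate unit, 8,9-acetonide | C=C(C(=O)OC)[C@H]1[C@H](O)/C=C(/COCc2ccc(OC)cc2)CC/C=C(/CO[Si](c2ccccc2)(c2ccccc2)C(C)(C)C)[C@@H]2OC(C)(C)O[C@@H]12 | intermediate
22 | macrolactone acetonide: trans-fused 6,12-olide (6R,7S), 8,9-O-isopropylidene, 14-OTBDPS, 15-OPMB | C=C1C(=O)O[C@@H]2/C=C(/COCc3ccc(OC)cc3)CC/C=C(/CO[Si](c3ccccc3)(c3ccccc3)C(C)(C)C)[C@@H]3OC(C)(C)O[C@H]3[C@@H]12 | intermediate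
23 | macrolactone 8,9-diol (14-OTBDPS, 15-OPMB) | C=C1C(=O)O[C@@H]2/C=C(/COCc3ccc(OC)cc3)CC/C=C(/CO[Si](c3ccccc3)(c3ccccc3)C(C)(C)C)[C@H](O)[C@@H](O)[C@@H]12 | intermediate
24 | angelic acid, (Z)-2-methylbut-2-enoic acid | C/C=C(/C)C(=O)O | starting material
25 | angelic 2,4,6-trichlorobenzoic anhydride | C/C=C(/C)C(=O)OC(=O)c1c(Cl)cc(Cl)cc1Cl | intermediate
26 | 8,9-di-O-angeloyl macrolactone (14-OTBDPS, 15-OPMB) | C=C1C(=O)O[C@@H]2/C=C(/COCc3ccc(OC)cc3)CC/C=C(/CO[Si](c3ccccc3)(c3ccccc3)C(C)(C)C)[C@H](OC(=O)/C(C)=C\C)[C@@H](OC(=O)/C(C)=C\C)[C@@H]12 | intermediate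
27 | 14-hydroxy 15-O-PMB bis-angelate | C=C1C(=O)O[C@@H]2/C=C(/COCc3ccc(OC)cc3)CC/C=C(/CO)[C@H](OC(=O)/C(C)=C\C)[C@@H](OC(=O)/C(C)=C\C)[C@@H]12 | intermediate
28 | 14-oxo 15-O-PMB bis-angelate | C=C1C(=O)O[C@@H]2/C=C(/COCc3ccc(OC)cc3)CC/C=C(/C=O)[C@H](OC(=O)/C(C)=C\C)[C@@H](OC(=O)/C(C)=C\C)[C@@H]12 | intermediate
29 | CNP0139154.1: (6R,7S,8S,9S)-8,9-bis(angeloyloxy)-15-hydroxy-14-oxogermacra-1(10)E,4E,11(13)-trien-12,6-olide | C=C1C(=O)O[C@@H]2/C=C(/CO)CC/C=C(/C=O)[C@H](OC(=O)/C(C)=C\C)[C@@H](OC(=O)/C(C)=C\C)[C@@H]12 | target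

## Step count and risks

Total steps: 19. Longest linear sequence: 15 (steps 1–4, then 9–19; the branch 5–8 then 9–19 is equally long).

The three steps most likely to fail:

**Step 14 (the proposed electroreductive macrocyclisation).** Risks are direct cathodic reduction of the enal or bromide, oligomerisation, and the wrong C6/C7 diastereomer. The fallback sets out from 20 and returns at 22. It separates C–C bond formation from lactonisation with known chemistry. An indium-mediated intramolecular Barbier allylation (In powder, THF/H2O, high dilution) stops at the open hydroxy ester. From a Z-2-(bromomethyl)enoate this is expected to be mainly the syn adduct, the 6-epi hydroxy ester F1. Saponification (LiOH, THF/H2O) gives the 6-epi hydroxy acid F2. Mitsunobu lactonisation (PPh3, DIAD, THF, 0 °C) then closes the five-membered lactone with inversion at the allylic C6, giving the trans-fused lactone 22.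

**Step 9 (Wittig geometry at C1=C10).** Both ketone arms are α-oxygenated, so the preference for the C2/C9-cis olefin is an estimate. The fallback sets out from 13 and 5 and returns at 15. It is a stepwise Horner–Wittig olefination. Alkaline hydrolysis of 13 (aq. NaOH, reflux) gives the diphenylphosphine oxide F3. Its dianion (n-BuLi, 2 equiv, THF, −78 °C) adds to ketone 5 to give separable β-hydroxy phosphine oxides. The diastereomer F4 (or its C1,C10-bis-epimer, which behaves the same way) is isolated by chromatography. Stereospecific syn-elimination (KH, DMF, 50 °C) then gives geometrically pure 15.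

**Step 16 (double angeloylation of the hindered trans-diol).** Risks are incomplete acylation, isomerisation to tiglate, or lactone migration to O8. The fallback sets out from 23 and returns at 26. It builds the Z-olefin on the ester instead of transferring an intact angeloyl group. Both hydroxyls are esterified with 2-[bis(2,2,2-trifluoroethoxy)phosphoryl]propanoic acid (DCC, cat. DMAP, CH2Cl2) to give the bis(phosphonopropionate) F5. A twofold Still–Gennari olefination with acetaldehyde (KN(SiMe3)2, 18-crown-6, THF, −78 °C) then gives the two Z-2-methylbut-2-enoates of 26; no aldehyde is present in the substrate at this stage.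

## Further compounds

F1 | step 14 | 6-epi hydroxy ester (6S,7S; C6–OH, methyl acrylate unit on C7, 8,9-acetonide, 14-OTBDPS, 15-OPMB) | C=C(C(=O)OC)[C@H]1[C@@H](O)/C=C(/COCc2ccc(OC)cc2)CC/C=C(/CO[Si](c2ccccc2)(c2ccccc2)C(C)(C)C)[C@@H]2OC(C)(C)O[C@@H]12
F2 | step 14 | 6-epi hydroxy acid (carboxylic acid of F1) | C=C(C(=O)O)[C@H]1[C@@H](O)/C=C(/COCc2ccc(OC)cc2)CC/C=C(/CO[Si](c2ccccc2)(c2ccccc2)C(C)(C)C)[C@@H]2OC(C)(C)O[C@@H]12
F3 | step 9 | [(E)-6-hydroxy-4-{[(4-methoxybenzyl)oxy]methyl}hex-4-en-1-yl]diphenylphosphine oxide | OC/C=C(\CCCP(=O)(c1ccccc1)c1ccccc1)COCc1ccc(OC)cc1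
F4 | step 9 | β-hydroxy phosphine oxide adduct of F3 and 5 (C10 tertiary alcohol, C1 diphenylphosphinoyl; diastereomer whose syn-elimination gives the C2/C9-cis olefin) | CCSC(SCC)[C@@H]1OC(C)(C)O[C@H]1[C@](O)(CO[Si](c2ccccc2)(c2ccccc2)C(C)(C)C)[C@@H](P(=O)(c2ccccc2)c2ccccc2)CC/C(COCc2ccc(OC)cc2)=C\CO
F5 | step 16 | 8,9-bis{2-[bis(2,2,2-trifluoroethoxy)phosphoryl]propanoate} of diol 23 | C=C1C(=O)O[C@@H]2/C=C(/COCc3ccc(OC)cc3)CC/C=C(/CO[Si](c3ccccc3)(c3ccccc3)C(C)(C)C)[C@H](OC(=O)C(C)P(=O)(OCC(F)(F)F)OCC(F)(F)F)[C@@H](OC(=O)C(C)P(=O)(OCC(F)(F)F)OCC(F)(F)F)[C@@H]12
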